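The benzo ring of the isocoumarin (C4a, C5, C6, C7, C8, C8a) carries three neighbouring carbon substituents: C1 on C8a, C4 on C4a and the ring A benzyl group on C5. It also carries OH on C6 and OMe on C8, beside the lactone carbonyl. That pattern is a homophthalate, so this ring is built from open chains. A 1,1-dimethoxy-3-silyloxypenta-1,3-diene, whose C4 terminus already holds the CH2–ring A arm, adds to an allene-1,3-dicarboxylate and forms C5–C4a and C8–C8a. Loss of methanol and an alkene shift aromatise the adduct. All six substituents are placed in one operation, with no C5/C7 ambiguity.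

Key step: step 10

Abbreviation used in names: Ar = 4-(benzyloxy)-2-methoxy-6-(methoxymethyl)phenyl, that is ring A with its phenol protected as the benzyl ether.
Remark on the chemistry: the target has no stereocentre. Allene 17 is axially chiral and is used as the racemate. The only stereochemical element of the route is the (Z) geometry of diene 14, which disappears on aromatisation.
Assumption: alcohol 1 is taken as a catalogue compound.

Step 1
Reactants: 1 3,5-bis(benzyloxy)benzyl alcohol
Product: 2 1,3-bis(benzyloxy)-5-(methoxymethyl)benzene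
Conditions: NaH, MeI, THF, 0 °C → rt
Reagents that add atoms: iodomethane, CI
Why: Williamson ether synthesis, in which the sodium alkoxide of the primary benzylic alcohol displaces iodide from MeI (SN2) while the two aryl benzyl ethers are inert to base.

Step 2
Reactants: 2 1,3-bis(benzyloxy)-5-(methoxymethyl)benzene
Product: 4 2,4-bis(benzyloxy)-6-(methoxymethyl)benzaldehyde, via aryl iminium chloride 3 (not isolated)
Conditions: POCl3, DMF, 0 → 60 °C; then aq. NaOH, 0 °C → rt
Reagents that add atoms: N,N-dimethylformamide, CN(C)C=O; water, O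
Why: Vilsmeier–Haack formylation, in which the chloroiminium ion attacks the carbon that is para to one benzyloxy group and ortho to the other rather than the carbon wedged between both, and since 2 is symmetric the two such sites are identical, so hydrolysis of 3 should give a single aldehyde.

Step 3
Reactants: 4 2,4-bis(benzyloxy)-6-(methoxymethyl)benzaldehyde
Product: 5 4-(benzyloxy)-2-hydroxy-6-(methoxymethyl)benzaldehyde
Conditions: MgBr2·OEt2, PhMe/Et2O, reflux; 1 M HCl work-up
Reagents that add atoms: none
Why: Chelation-directed ether cleavage, in which magnesium binds the aldehyde oxygen and the ortho benzyloxy oxygen in a six-membered chelate so that bromide removes only that benzyl group (SN2 at the benzylic CH2), which tells the two ring A oxygens apart while the para benzyl ether and the aliphatic methyl ether are left alone.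

Step 4
Reactants: 5 4-(benzyloxy)-2-hydroxy-6-(methoxymethyl)benzaldehyde
Product: 6 4-(benzyloxy)-2-methoxy-6-(methoxymethyl)benzaldehyde
Conditions: MeI, K2CO3, DMF, rt
Reagents that add atoms: iodomethane, CI
Why: Williamson O-methylation of the only free phenol, which fixes OMe ortho and OBn para to the carbon that becomes the diarylmethane bridge, exactly as ring A of the target requires.

Step 5
Reactants: 6 4-(benzyloxy)-2-methoxy-6-(methoxymethyl)benzaldehyde; 7 Meldrum's acid (2,2-dimethyl-1,3-dioxane-4,6-dione)
Product: 10 3-Ar-propanoic acid, via arylidene Meldrum's acid 8 (not isolated), via benzyl Meldrum's acid 9 (not isolated)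
Conditions: HCO2H/Et3N (triethylammonium formate), 95–100 °C
Reagents that add atoms: none
Why: Knoevenagel condensation to 8, conjugate hydride transfer from formate to give 9, then hydrolysis and decarboxylation in the same hot buffer extend the aldehyde by two carbons without ever making the ring A benzylic halide, which would ionise easily and be trapped by the neighbouring CH2OMe oxygen.

Step 6
Reactants: 10 3-Ar-propanoic acid; 11 1,1-dimethoxyethene
Product: 13 5-Ar-1,1-dimethoxypent-1-en-3-one, via acid chloride 12 (not isolated)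
Conditions: (COCl)2, cat. DMF, CH2Cl2, 0 °C → rt, evaporate; then 11 (2.5 equiv), Et2O, 0 °C → reflux; non-aqueous isolation
Reagents that add atoms: none
Why: C-acylation of a ketene acetal, in which the nucleophilic CH2 terminus of 11 attacks 12 and a second equivalent of 11 takes up the HCl so that the dimethoxycarbenium intermediate loses a proton rather than a methyl group, while Friedel–Crafts closure to an indanone is impossible because both positions ortho to the side chain are substituted.

Step 7
Reactants: 13 5-Ar-1,1-dimethoxypent-1-en-3-one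
Product: 14 (Z)-5-Ar-1,1-dimethoxy-3-(trimethylsilyloxy)penta-1,3-diene
Conditions: TMSOTf, Et3N, Et2O, 0 °C; decant from the ammonium salt, evaporate, use crude
Reagents that add atoms: trimethylsilyl trifluoromethanesulfonate, C[Si](C)(C)OS(=O)(=O)C(F)(F)F
Why: Soft enolisation (enol silylation), in which O-silylation of the vinylogous carbonate carbonyl gives a delocalised cation that Et3N deprotonates at the only available CH2 next to the carbonyl, and the (Z) isomer with OSi and CH2Ar cis should prevail because it avoids allylic strain between CH2Ar and the dimethoxyvinyl group.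

Step 8
Reactants: 15 dimethyl 3-oxopentanedioate
Product: 16 dibenzyl 3-oxopentanedioate
Conditions: BnOH (2.5 equiv), cat. DMAP, PhMe, reflux, MeOH distilled off
Reagents that add atoms: benzyl alcohol, OCc1ccccc1
Why: Transesterification of a β-keto ester driven by removal of methanol, chosen because the aromatic ester of the later homophthalate sits between two ortho substituents and para to a phenoxide and would resist saponification, whereas benzyl esters leave under neutral hydrogenolysis together with the ring A benzyl ether.

Step 9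
Reactants: 16 dibenzyl 3-oxopentanedioate
Product: 17 dibenzyl penta-2,3-dienedioate (racemic)
Conditions: 2-chloro-1,3-dimethylimidazolinium chloride, Et3N, CH2Cl2, 0 °C → rt
Reagents that add atoms: none
Why: Dehydration of a 3-oxoglutarate to the allene-1,3-dicarboxylate, in which the chloroamidinium salt turns the enol oxygen into a urea leaving group and Et3N removes the acidic proton on the far side (E1cB-type elimination) to give the cumulated diene.

Step 10
Reactants: 14 (Z)-5-Ar-1,1-dimethoxy-3-(trimethylsilyloxy)penta-1,3-diene; 17 dibenzyl penta-2,3-dienedioate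
Product: 20 dibenzyl 3-(ArCH2)-4-hydroxy-6-methoxyhomophthalate, via cyclohexene cycloadduct 18 (not isolated), via aryl silyl ether 19 (not isolated)
Conditions: 14 (1.3 equiv), PhMe, 0 → 60 °C; then MeOH, cat. PPTS, rt
Reagents that add atoms: none
Why: The terminus of 14 that bears CH2Ar (future C5) is the nucleophilic end of the diene, because the silyloxy group and, through conjugation, the ketene acetal both push electrons to it, so it bonds to the electrophilic central carbon of 17 (future C4a) while the acetal carbon (future C8) bonds to the neighbouring ester-bearing carbon (future C8a), either in one asynchronous [4+2] event or by Mukaiyama–Michael addition followed by closure of the ester dienolate onto the dimethoxycarbenium ion, to give 18. Loss of methanol across C8–C8a and migration of the exocyclic C4a=CH double bond into the ring with loss of H5 make arene 19, and acid-catalysed methanolysis of its aryl silyl ether frees the C6 phenol of 20. The closest known reaction type is the Diels–Alder/aromatisation of 1,1-dialkoxy-3-silyloxybutadienes and 1-alkoxy-1,3-bis(silyloxy)butadienes with allene-1,3-dicarboxylates, which delivers hydroxy- and alkoxy-homophthalates. The single new ring, the six-membered carbocycle C4a–C5–C6–C7–C8–C8a, is closed intermolecularly from four diene carbons and two allene carbons. No stereocentre has to be controlled, since the two sp3 centres and the alkene geometry of 18 as well as the axial chirality of 17 vanish on aromatisation. The step needs regioselectivity, which the matched polarisation of the two partners secures and which puts OMe beside the aromatic ester and CH2Ar beside the acetic ester arm; the two C=C bonds of 17 are equivalent by symmetry, and the (Z) geometry of 14 keeps CH2Ar on the outside of the s-cis diene so that the reactive conformation is accessible.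

Step 11
Reactants: 20 dibenzyl 3-(ArCH2)-4-hydroxy-6-methoxyhomophthalate
Product: 21 4-hydroxy-3-[4-hydroxy-2-methoxy-6-(methoxymethyl)benzyl]-6-methoxyhomophthalic acid
Conditions: H2 (1 atm), 10% Pd/C, EtOAc/THF, rt; filter, evaporate, use crude
Reagents that add atoms: none
Why: Catalytic hydrogenolysis, in which the two benzyl esters and the aryl benzyl ether, all with carboxylate or phenoxide leaving groups, are cleaved far faster than the aliphatic benzylic methyl ether of ring A, so one neutral operation frees both acids and the ring A phenol before any reducible C3=C4 alkene exists.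

Step 12
Reactants: 21 4-hydroxy-3-[4-hydroxy-2-methoxy-6-(methoxymethyl)benzyl]-6-methoxyhomophthalic acid
Product: 24 4-hydroxy-3-[4-hydroxy-2-methoxy-6-(methoxymethyl)benzyl]-6-methoxy-2-(2-oxopropyl)benzoic acid, via C4-acetyl anhydride 22 (not isolated), via beta-keto diacid 23 (not isolated)
Conditions: Ac2O, pyridine, cat. DMAP, rt; evaporate; then 2 M NaOH, THF, rt, Ar; then 1 M HCl, 0 °C → rt
Reagents that add atoms: acetic anhydride, CC(=O)OC(C)=O; water (as hydroxide), O
Why: Dakin–West-type C-acetylation of a homophthalic anhydride, in which Ac2O caps both phenols and closes the cyclic anhydride, pyridine/DMAP enolise the doubly activated C4 methylene and acetylate it to 22, hydroxide then opens the anhydride and cleaves the aryl acetates to 23, and acidification lets this β-keto acid lose CO2 at room temperature, so that the hot mineral acid which could break the acid-labile dialkoxybenzyl–arene bond at C5 is never needed.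

Step 13
Reactants: 24 4-hydroxy-3-[4-hydroxy-2-methoxy-6-(methoxymethyl)benzyl]-6-methoxy-2-(2-oxopropyl)benzoic acid
Product: 26 6-hydroxy-5-[4-hydroxy-2-methoxy-6-(methoxymethyl)benzyl]-8-methoxy-3-methyl-1H-isochromen-1-one (target), via bis(trifluoroacetate) 25 (not isolated)
Conditions: (CF3CO)2O, pyridine, CH2Cl2, 0 °C; then MeOH, rt
Reagents that add atoms: none
Why: Enol lactonisation (cyclodehydration of a δ-keto acid through a mixed anhydride), in which the anhydride reagent activates the benzoic acid, the ketone oxygen closes the six-membered lactone and pyridine removes H4 to give the conjugated 2-pyranone ring, while the two phenols are only masked in passing as the trifluoroacetates of 25, which methanol and pyridine cleave at room temperature without opening the lactone.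

Compound list
1 | 3,5-bis(benzyloxy)benzyl alcohol | OCc1cc(OCc2ccccc2)cc(OCc2ccccc2)c1 | starting material
2 | 1,3-bis(benzyloxy)-5-(methoxymethyl)benzene | COCc1cc(OCc2ccccc2)cc(OCc2ccccc2)c1 | intermediate
3 | N-{[2,4-bis(benzyloxy)-6-(methoxymethyl)phenyl]methylidene}-N-methylmethanaminium chloride | C[N+](C)=Cc1c(COC)cc(OCc2ccccc2)cc1OCc1ccccc1.[Cl-] | intermediate
4 | 2,4-bis(benzyloxy)-6-(methoxymethyl)benzaldehyde | O=Cc1c(COC)cc(OCc2ccccc2)cc1OCc1ccccc1 | intermediate
5 | 4-(benzyloxy)-2-hydroxy-6-(methoxymethyl)benzaldehyde | O=Cc1c(COC)cc(OCc2ccccc2)cc1O | intermediate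
6 | 4-(benzyloxy)-2-methoxy-6-(methoxymethyl)benzaldehyde | O=Cc1c(COC)cc(OCc2ccccc2)cc1OC | intermediate
7 | Meldrum's acid (2,2-dimethyl-1,3-dioxane-4,6-dione) | CC1(C)OC(=O)CC(=O)O1 | starting material
8 | 5-{[4-(benzyloxy)-2-methoxy-6-(methoxymethyl)phenyl]methylidene}-2,2-dimethyl-1,3-dioxane-4,6-dione | CC1(C)OC(=O)C(=Cc2c(COC)cc(OCc3ccccc3)cc2OC)C(=O)O1 | intermediate
9 | 5-{[4-(benzyloxy)-2-methoxy-6-(methoxymethyl)phenyl]methyl}-2,2-dimethyl-1,3-dioxane-4,6-dione | CC1(C)OC(=O)C(Cc2c(COC)cc(OCc3ccccc3)cc2OC)C(=O)O1 | intermediate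
10 | 3-[4-(benzyloxy)-2-methoxy-6-(methoxymethyl)phenyl]propanoic acid | OC(=O)CCc1c(COC)cc(OCc2ccccc2)cc1OC | intermediate
11 | 1,1-dimethoxyethene | C=C(OC)OC | starting material
12 | 3-[4-(benzyloxy)-2-methoxy-6-(methoxymethyl)phenyl]propanoyl chloride | ClC(=O)CCc1c(COC)cc(OCc2ccccc2)cc1OC | intermediate
13 | 5-[4-(benzyloxy)-2-methoxy-6-(methoxymethyl)phenyl]-1,1-dimethoxypent-1-en-3-one | COC(OC)=CC(=O)CCc1c(COC)cc(OCc2ccccc2)cc1OC | intermediate
14 | (Z)-5-[4-(benzyloxy)-2-methoxy-6-(methoxymethyl)phenyl]-1,1-dimethoxy-3-(trimethylsilyloxy)penta-1,3-diene | C[Si](C)(C)O/C(C=C(OC)OC)=C\Cc1c(COC)cc(OCc2ccccc2)cc1OC | intermediate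
15 | dimethyl 3-oxopentanedioate | COC(=O)CC(=O)CC(=O)OC | starting material
16 | dibenzyl 3-oxopentanedioate | O=C(CC(=O)OCc1ccccc1)CC(=O)OCc1ccccc1 | intermediate
17 | dibenzyl penta-2,3-dienedioate (racemic) | O=C(C=C=CC(=O)OCc1ccccc1)OCc1ccccc1 | intermediate
18 | benzyl 5-(ArCH2)-6-[2-(benzyloxy)-2-oxoethylidene]-2,2-dimethoxy-4-(trimethylsilyloxy)cyclohex-3-ene-1-carboxylate (mixture of stereoisomers, transient) | O=C(OCc1ccccc1)C=C1C(Cc2c(COC)cc(OCc3ccccc3)cc2OC)C(O[Si](C)(C)C)=CC(OC)(OC)C1C(=O)OCc1ccccc1 | intermediate
19 | dibenzyl 3-(ArCH2)-6-methoxy-4-(trimethylsilyloxy)homophthalate | O=C(Cc1c(Cc2c(COC)cc(OCc3ccccc3)cc2OC)c(O[Si](C)(C)C)cc(OC)c1C(=O)OCc1ccccc1)OCc1ccccc1 | intermediate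
20 | dibenzyl 3-(ArCH2)-4-hydroxy-6-methoxyhomophthalate (benzyl 2-[2-(benzyloxy)-2-oxoethyl]-3-(ArCH2)-4-hydroxy-6-methoxybenzoate) | O=C(Cc1c(Cc2c(COC)cc(OCc3ccccc3)cc2OC)c(O)cc(OC)c1C(=O)OCc1ccccc1)OCc1ccccc1 | intermediate
21 | 2-(carboxymethyl)-4-hydroxy-3-[4-hydroxy-2-methoxy-6-(methoxymethyl)benzyl]-6-methoxybenzoic acid | OC(=O)Cc1c(Cc2c(COC)cc(O)cc2OC)c(O)cc(OC)c1C(=O)O | intermediate
22 | 4-acetyl-5-[4-acetoxy-2-methoxy-6-(methoxymethyl)benzyl]-8-methoxy-1,3-dioxoisochroman-6-yl acetate (drawn as the keto form, readily enolised at C4) | CC(=O)C1C(=O)OC(=O)c2c(OC)cc(OC(C)=O)c(Cc3c(COC)cc(OC(C)=O)cc3OC)c12 | intermediate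
23 | 2-(1-carboxy-2-oxopropyl)-4-hydroxy-3-[4-hydroxy-2-methoxy-6-(methoxymethyl)benzyl]-6-methoxybenzoic acid (racemic, transient) | CC(=O)C(C(=O)O)c1c(Cc2c(COC)cc(O)cc2OC)c(O)cc(OC)c1C(=O)O | intermediate
24 | 4-hydroxy-3-[4-hydroxy-2-methoxy-6-(methoxymethyl)benzyl]-6-methoxy-2-(2-oxopropyl)benzoic acid | CC(=O)Cc1c(Cc2c(COC)cc(O)cc2OC)c(O)cc(OC)c1C(=O)O | intermediate
25 | bis(trifluoroacetate) of 26 (both phenols esterified) | COCc1cc(OC(=O)C(F)(F)F)cc(OC)c1Cc1c(OC(=O)C(F)(F)F)cc(OC)c2c(=O)oc(C)cc12 | intermediate
26 | 6-hydroxy-5-[4-hydroxy-2-methoxy-6-(methoxymethyl)benzyl]-8-methoxy-3-methyl-1H-isochromen-1-one | COCc1cc(O)cc(OC)c1Cc1c(O)cc(OC)c2c(=O)oc(C)cc12 | target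

Total step count: 13. Longest linear sequence: 11 (steps 1–7 and 10–13). Steps 8 and 9 form the short allene branch.

Steps most likely to fail

Step 10 (key step). The diene terminus that carries CH2Ar may react too slowly. Oligomerisation of the allene, hydrolysis of the diene, or bond formation through the internal diene carbon could then take over. The fallback makes the same two bonds one after the other under anionic conditions. It sets out from enone 13 and allene 17.
- LiN(SiMe3)2 (THF, −78 °C) converts 13 into its cross-conjugated lithium dienolate.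
- This dienolate adds through the carbon bearing CH2Ar to the central carbon of 17. After a buffered quench this should give the acyclic glutaconate adduct dibenzyl 3-[1-Ar-5,5-dimethoxy-3-oxopent-4-en-2-yl]pent-2-enedioate F1.
- DBU in MeCN then deprotonates the glutaconate. The carbanion adds to the dimethoxyvinyl carbon (6-endo-trig addition–elimination of methoxide), and tautomerisation to the phenol brings the sequence back to the route at 20.

Step 6. Chloride may demethylate the dimethoxycarbenium intermediate, or adventitious moisture may hydrolyse the ketene acetal during isolation. Dehydrochlorination of the acid chloride to a ketene would also consume material. The fallback accepts the β-keto ester oxidation pattern and corrects the oxygen substituents after the ring is built. It sets out from acid 10.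
- Carbonyldiimidazole, then KO2CCH2CO2Me, MgCl2 and Et3N (magnesium malonate chain extension), give methyl 5-Ar-3-oxopentanoate F2.
- TMSOTf (2.2 equiv) and Et3N give (3Z)-5-Ar-1-methoxy-1,3-bis(trimethylsilyloxy)penta-1,3-diene F3.
- Cycloaddition and aromatisation with 17 under the conditions of step 10 give dibenzyl 3-(ArCH2)-4,6-dihydroxyhomophthalate F4.
- BnBr and K2CO3 alkylate only the phenol that is not hydrogen-bonded to the ester, giving dibenzyl 3-(ArCH2)-4-(benzyloxy)-6-hydroxyhomophthalate F5.
- MeI and K2CO3 then methylate the chelated phenol, giving dibenzyl 3-(ArCH2)-4-(benzyloxy)-6-methoxyhomophthalate F6.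
- Hydrogenolysis under the conditions of step 11 removes all four benzyl groups and comes back to the route at 21.

Step 12. The peri CH2 group at C5 may shield C4, so that acetylation stops at the enol oxygen and the hydrolysis merely returns the diacid. The fallback builds the methyl ketone at the carboxyl carbon of the acetic arm instead of acylating C4. It sets out from 20.
- LiOH (THF/H2O, rt) cleaves only the unhindered aliphatic benzyl ester, giving [2-(benzyloxycarbonyl)-6-(ArCH2)-5-hydroxy-3-methoxyphenyl]acetic acid F7.
- EDC·HCl, HOBt, MeNH(OMe)·HCl and iPr2NEt give the Weinreb amide F8.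
- Excess MeMgBr (THF, −20 → 0 °C) gives benzyl 3-(ArCH2)-4-hydroxy-6-methoxy-2-(2-oxopropyl)benzoate F9. The di-ortho-substituted aromatic ester should be too hindered to react.
- H2 with 10% Pd/C removes the benzyl ester and the benzyl ether and comes back to the route at 24.

Further compounds
F1 | step 10 | dibenzyl 3-[1-Ar-5,5-dimethoxy-3-oxopent-4-en-2-yl]pent-2-enedioate (racemic, alkene isomers) | O=C(OCc1ccccc1)C=C(CC(=O)OCc1ccccc1)C(Cc1c(COC)cc(OCc2ccccc2)cc1OC)C(=O)C=C(OC)OC
F2 | step 6 | methyl 5-Ar-3-oxopentanoate | COC(=O)CC(=O)CCc1c(COC)cc(OCc2ccccc2)cc1OC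
F3 | step 6 | (3Z)-5-Ar-1-methoxy-1,3-bis(trimethylsilyloxy)penta-1,3-diene | C[Si](C)(C)O/C(C=C(OC)O[Si](C)(C)C)=C\Cc1c(COC)cc(OCc2ccccc2)cc1OC
F4 | step 6 | dibenzyl 3-(ArCH2)-4,6-dihydroxyhomophthalate | O=C(Cc1c(Cc2c(COC)cc(OCc3ccccc3)cc2OC)c(O)cc(O)c1C(=O)OCc1ccccc1)OCc1ccccc1
F5 | step 6 | dibenzyl 3-(ArCH2)-4-(benzyloxy)-6-hydroxyhomophthalate | O=C(Cc1c(Cc2c(COC)cc(OCc3ccccc3)cc2OC)c(OCc2ccccc2)cc(O)c1C(=O)OCc1ccccc1)OCc1ccccc1
F6 | step 6 | dibenzyl 3-(ArCH2)-4-(benzyloxy)-6-methoxyhomophthalate | O=C(Cc1c(Cc2c(COC)cc(OCc3ccccc3)cc2OC)c(OCc2ccccc2)cc(OC)c1C(=O)OCc1ccccc1)OCc1ccccc1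
F7 | step 12 | [2-(benzyloxycarbonyl)-6-(ArCH2)-5-hydroxy-3-methoxyphenyl]acetic acid | OC(=O)Cc1c(Cc2c(COC)cc(OCc3ccccc3)cc2OC)c(O)cc(OC)c1C(=O)OCc1ccccc1
F8 | step 12 | benzyl 3-(ArCH2)-4-hydroxy-6-methoxy-2-{2-[methoxy(methyl)amino]-2-oxoethyl}benzoate | CON(C)C(=O)Cc1c(Cc2c(COC)cc(OCc3ccccc3)cc2OC)c(O)cc(OC)c1C(=O)OCc1ccccc1
F9 | step 12 | benzyl 3-(ArCH2)-4-hydroxy-6-methoxy-2-(2-oxopropyl)benzoate | CC(=O)Cc1c(Cc2c(COC)cc(OCc3ccccc3)cc2OC)c(O)cc(OC)c1C(=O)OCc1ccccc1
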